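**Plan**

1. Retrosynthesis first cuts the two ester C–O bonds (malonic acid plus two molecules of labd-13E-ene-8α,15-diol), then C12–C13 (sp3–sp2 coupling with an E-enol triflate) and C11=C12 (methylenation), back to an 8α-silyloxy drimane 11-aldehyde (terpenoid numbering throughout the discussion).
2. Enabling feature: ring B holds the C8 carbinol (O and CH3 on C8) next to C9, with the trans C5–C10 fusion on its other side. C5–C10 and C8–C9 are therefore cut together, giving diene C5=C6–C7=C8(OSi)CH3 and dienophile C9=C10–CHO linked by C1–C4 of ring A, a 1,7,9-decatriene.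
3. Forward, the acyclic trienal is joined in the order C5–C6 (iodo-olefination of 2,2-dimethylpent-4-enal), C6–C7 (epoxide opening), C1–C10 (B-alkyl Suzuki coupling with the enol triflate of ethyl acetoacetate). The C8 ketone then becomes the (Z)-silyl dienol ether and C11 the aldehyde.
4. Rings A and B close together in one intramolecular Diels–Alder step. Hydrogenation, methylenation, a second B-alkyl Suzuki coupling with the same triflate, reduction, desilylation and double esterification finish the synthesis.
5. Stereochemistry: C5, C8, C9 and C10 all arise in the cycloaddition. Their relative configuration comes from the 2E, 8E and 10Z alkene geometries and the endo mode, their absolute configuration from a chiral oxazaborolidinium catalyst. Both 13E alkenes come from the E geometry of the enol triflate.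

Key step: step 9

Assumption: the sense of induction follows the accepted pre-transition-state model for oxazaborolidinium-bound enals (formyl C–H···O contact, s-trans enal stacked on the neighbouring phenyl group), which assigns attack on the Si face of C9 to the (R)-configured catalyst.

**Route**

Step 1
Reactants: 1 ethyl acetoacetate
Product: 2 ethyl (2E)-3-{[(trifluoromethyl)sulfonyl]oxy}but-2-enoate
Conditions: Tf2O, aq. Me4NOH, hexanes, 5 °C
Reagents that add atoms: triflic anhydride, O=S(=O)(OS(=O)(=O)C(F)(F)F)C(F)(F)F
Why: O-triflation of the acetoacetate enolate under Schotten–Baumann-type conditions, where the non-chelating tetramethylammonium counter-ion should favour the open enolate and so place the triflate trans to the ester (E).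

Step 2
Reactants: 3 2,2-dimethylpent-4-enal
Product: 4 (1E)-1-iodo-3,3-dimethylhexa-1,5-diene
Conditions: CrCl2 (6 equiv), CHI3 (2 equiv), THF/dioxane, 0 °C → rt
Reagents that add atoms: iodoform, IC(I)I
Why: Takai iodo-olefination of a non-enolisable aldehyde, in which the α-quaternary centre should reinforce the intrinsic E preference of the anti-elimination from the geminal dichromium adduct.

Step 3
Reactants: 4 (1E)-1-iodo-3,3-dimethylhexa-1,5-diene; 5 racemic 2-methyloxirane
Product: 7 racemic (4E)-6,6-dimethylnona-4,8-dien-2-ol, via alkenyllithium 6 (not isolated)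
Conditions: t-BuLi (2.05 equiv), Et2O, −78 °C; then BF3·OEt2, 2-methyloxirane, −78 °C
Reagents that add atoms: none
Why: Iodine–lithium exchange occurs with retention of the E geometry and the BF3-assisted SN2 opening takes place at the unsubstituted epoxide carbon; the racemic carbinol centre is removed in step 5.

Step 4
Reactants: 7 racemic (4E)-6,6-dimethylnona-4,8-dien-2-ol; 2 ethyl (2E)-3-{[(trifluoromethyl)sulfonyl]oxy}but-2-enoate
Product: 9 ethyl (2E,8E)-11-hydroxy-3,7,7-trimethyldodeca-2,8-dienoate, via B-alkyl-9-BBN borinate 8 (not isolated)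
Conditions: 9-BBN (2.2 equiv), THF, 0 °C → rt; then 2, PdCl2(dppf) (5 mol%), K3PO4, DMF/H2O, rt → 50 °C
Reagents that add atoms: none
Why: 9-BBN adds anti-Markovnikov to the terminal alkene only (the hydroxyl is masked in situ as its borinate and the hindered internal alkene is inert), and the B-alkyl Suzuki–Miyaura coupling retains the triflate geometry, fixing the 2E trisubstituted enoate.

Step 5
Reactants: 9 ethyl (2E,8E)-11-hydroxy-3,7,7-trimethyldodeca-2,8-dienoate
Product: 10 ethyl (2E,8E)-3,7,7-trimethyl-11-oxododeca-2,8-dienoate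
Conditions: Dess–Martin periodinane, pyridine, CH2Cl2, 0 °C → rt
Reagents that add atoms: none
Why: Dess–Martin oxidation under buffered, non-basic conditions should give the β,γ-unsaturated methyl ketone without migration of the 8E alkene into conjugation.

Step 6
Reactants: 10 ethyl (2E,8E)-3,7,7-trimethyl-11-oxododeca-2,8-dienoate
Product: 11 ethyl (2E,8E,10Z)-11-[(tert-butyldimethylsilyl)oxy]-3,7,7-trimethyldodeca-2,8,10-trienoate
Conditions: TBSOTf (1.2 equiv), Et3N (2 equiv), CH2Cl2, −78 °C
Reagents that add atoms: tert-butyldimethylsilyl triflate, CC(C)(C)[Si](C)(C)OS(=O)(=O)C(F)(F)F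
Why: Soft enolisation removes the doubly activated methylene proton between carbonyl and alkene in preference to a methyl proton, giving the conjugated dienol ether; the 10Z isomer (silyloxy cis to the diene chain, methyl away from it) is expected to prevail and the enoate is not enolised.

Step 7
Reactants: 11 ethyl (2E,8E,10Z)-11-[(tert-butyldimethylsilyl)oxy]-3,7,7-trimethyldodeca-2,8,10-trienoate
Product: 12 (2E,8E,10Z)-11-[(tert-butyldimethylsilyl)oxy]-3,7,7-trimethyldodeca-2,8,10-trien-1-ol
Conditions: iBu2AlH (2.5 equiv), CH2Cl2, −78 °C; aq. potassium sodium tartrate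
Reagents that add atoms: none
Why: 1,2-Reduction of the enoate by iBu2AlH at low temperature leaves the silyl dienol ether untouched, and the neutral tartrate work-up avoids its hydrolysis.

Step 8
Reactants: 12 (2E,8E,10Z)-11-[(tert-butyldimethylsilyl)oxy]-3,7,7-trimethyldodeca-2,8,10-trien-1-ol
Product: 13 (2E,8E,10Z)-11-[(tert-butyldimethylsilyl)oxy]-3,7,7-trimethyldodeca-2,8,10-trienal
Conditions: MnO2 (excess), CH2Cl2, rt
Reagents that add atoms: none
Why: Heterogeneous, neutral MnO2 oxidation is selective for the allylic alcohol and should keep both the 2E geometry and the dienol ether.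

Step 9
Reactants: 13 (2E,8E,10Z)-11-[(tert-butyldimethylsilyl)oxy]-3,7,7-trimethyldodeca-2,8,10-trienal
Product: 14 (5S,8R,9R,10S)-8α-(tert-butyldimethylsilyloxy)drim-6-en-11-al (trans-fused; 9β-CHO, 10β-CH3, 5α-H, 8β-CH3)
Conditions: (R)-3,3-diphenyl-1-(2-methylphenyl)tetrahydro-1H,3H-pyrrolo[1,2-c][1,3,2]oxazaborole (20 mol%), Tf2NH (18 mol%), CH2Cl2, 0.01 M, −78 → −40 °C
Reagents that add atoms: none
Why: Proposed new method: the chiral boron cation binds the formyl oxygen of the s-trans enal and lowers its LUMO, and the electron-rich silyl dienol ether adds across C9=C10 in an asynchronous [4+2] process in which the C5–C10 bond leads (vinylogous Mukaiyama–Michael character) and the C8–C9 bond follows before any bond rotation; the closest known reactions are Lewis-acid-promoted intramolecular Diels–Alder reactions of 1,7,9-decatrienes with a terminal carbonyl activator and oxazaborolidinium-catalysed Diels–Alder reactions of enals with silyloxy dienes. Ring A closes by 6-exo attack of C5 on the enal β-carbon C10 with the C1–C4 tether folded as a chair, and ring B is the cyclohexene ring of the cycloaddition itself (a 6-(enolexo)-exo-trig closure of C9 onto the silyloxocarbenium carbon C8 in the stepwise limit), so the product is a tertiary allylic silyl ether. C9 and C10 are related by the 2E geometry (formyl cis to the C10 methyl), C5 by the 8E geometry together with the endo position of the complexed formyl group (H5 trans to the C10 methyl, trans fusion), and C8 by the 10Z geometry, whose inward silyloxy group ends cis to H5 (8α-O, 8β-CH3). The absolute configuration comes from the catalyst, whose phenyl group covers one face of the bound enal so that the diene reaches the Si face of C9. The step needs endo over exo selectivity (secured by the E-dienophile with its terminal, Lewis-acid-bound formyl group and the chair tether), cycloaddition over 1,2-addition (the competing aldol closure would need an eight-membered ring) and retention of the diene geometry (secured by low temperature and immediate intramolecular capture of any open intermediate).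

Step 10
Reactants: 14 8α-(tert-butyldimethylsilyloxy)drim-6-en-11-al
Product: 15 8α-(tert-butyldimethylsilyloxy)driman-11-al
Conditions: H2 (1 atm), 5% Rh/Al2O3, EtOAc, rt
Reagents that add atoms: none
Why: Heterogeneous hydrogenation of the only C=C bond creates no stereocentre, and rhodium in a neutral aprotic solvent should avoid hydrogenolysis of the allylic C–O bond and reduction of the hindered aldehyde.

Step 11
Reactants: 15 8α-(tert-butyldimethylsilyloxy)driman-11-al
Product: 16 8α-(tert-butyldimethylsilyloxy)-13,14,15,16-tetranorlabd-11-ene (9β-vinyl)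
Conditions: Ph3PCH3Br, KOtBu, THF, 0 °C → rt
Reagents that add atoms: methyltriphenylphosphonium bromide, C[P+](c1ccccc1)(c1ccccc1)c1ccccc1.[Br-]
Why: Wittig methylenation with the unstabilised ylide reaches the hindered aldehyde; C9 already carries the more stable equatorial formyl group, and the equatorial silyloxy group is poorly aligned for β-elimination.

Step 12
Reactants: 16 8α-(tert-butyldimethylsilyloxy)-13,14,15,16-tetranorlabd-11-ene; 2 ethyl (2E)-3-{[(trifluoromethyl)sulfonyl]oxy}but-2-enoate
Product: 18 ethyl 8α-(tert-butyldimethylsilyloxy)labd-13E-en-15-oate, via B-alkyl-9-BBN borane 17 (not isolated)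
Conditions: 9-BBN (1.5 equiv), THF, rt → 50 °C; then 2, PdCl2(dppf) (5 mol%), K3PO4, DMF/H2O, 50 °C
Reagents that add atoms: none
Why: 9-BBN places boron on the terminal carbon C12 of the only alkene, and the B-alkyl Suzuki–Miyaura coupling with retention of the triflate geometry forms C12–C13 and fixes the 13E enoate.

Step 13
Reactants: 18 ethyl 8α-(tert-butyldimethylsilyloxy)labd-13E-en-15-oate
Product: 19 8α-(tert-butyldimethylsilyloxy)labd-13E-en-15-ol
Conditions: iBu2AlH (2.5 equiv), CH2Cl2, −78 °C; aq. potassium sodium tartrate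
Reagents that add atoms: none
Why: 1,2-Reduction of the enoate by iBu2AlH gives the allylic alcohol without touching the trisubstituted alkene or the tertiary silyl ether.

Step 14
Reactants: 19 8α-(tert-butyldimethylsilyloxy)labd-13E-en-15-ol
Product: 20 labd-13E-ene-8α,15-diol
Conditions: Bu4NF (4 equiv), THF, 60 °C
Reagents that add atoms: none
Why: Fluoride-induced cleavage of the hindered tertiary silyl ether needs heating, which is acceptable because no base- or fluoride-sensitive group is present.

Step 15
Reactants: 20 labd-13E-ene-8α,15-diol (2.05 equiv); 21 malonic acid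
Product: 22 bis[(13E)-8α-hydroxylabd-13-en-15-yl] propanedioate (CNP0254645.1)
Conditions: DCC (2.2 equiv), DMAP (0.1 equiv), CH2Cl2/THF, 0 °C → rt
Reagents that add atoms: none
Why: Steglich esterification acylates only the primary allylic hydroxyl, the hindered tertiary 8-hydroxyl being inert, so two diol molecules per malonic acid should give the symmetrical diester.

**Compound list**

1 | ethyl acetoacetate | CCOC(=O)CC(C)=O | starting material
2 | ethyl (2E)-3-{[(trifluoromethyl)sulfonyl]oxy}but-2-enoate | CCOC(=O)/C=C(\C)OS(=O)(=O)C(F)(F)F | intermediate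
3 | 2,2-dimethylpent-4-enal | C=CCC(C)(C)C=O | starting material
4 | (1E)-1-iodo-3,3-dimethylhexa-1,5-diene | C=CCC(C)(C)/C=C/I | intermediate
5 | racemic 2-methyloxirane | CC1CO1 | starting material
6 | [(1E)-3,3-dimethylhexa-1,5-dien-1-yl]lithium | [Li]/C=C/C(C)(C)CC=C | intermediate
7 | racemic (4E)-6,6-dimethylnona-4,8-dien-2-ol | CC(O)C/C=C/C(C)(C)CC=C | intermediate
8 | B-alkyl-9-BBN borinate of 7 (boron on the terminal carbon and on oxygen) | CC(OB1C2CCCC1CCC2)C/C=C/C(C)(C)CCCB1C2CCCC1CCC2 | intermediate
9 | ethyl (2E,8E)-11-hydroxy-3,7,7-trimethyldodeca-2,8-dienoate (racemic) | CCOC(=O)/C=C(\C)CCCC(C)(C)/C=C/CC(C)O | intermediate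
10 | ethyl (2E,8E)-3,7,7-trimethyl-11-oxododeca-2,8-dienoate | CCOC(=O)/C=C(\C)CCCC(C)(C)/C=C/CC(C)=O | intermediate
11 | ethyl (2E,8E,10Z)-11-[(tert-butyldimethylsilyl)oxy]-3,7,7-trimethyldodeca-2,8,10-trienoate | CCOC(=O)/C=C(\C)CCCC(C)(C)/C=C/C=C(/C)O[Si](C)(C)C(C)(C)C | intermediate
12 | (2E,8E,10Z)-11-[(tert-butyldimethylsilyl)oxy]-3,7,7-trimethyldodeca-2,8,10-trien-1-ol | OC/C=C(\C)CCCC(C)(C)/C=C/C=C(/C)O[Si](C)(C)C(C)(C)C | intermediate
13 | (2E,8E,10Z)-11-[(tert-butyldimethylsilyl)oxy]-3,7,7-trimethyldodeca-2,8,10-trienal | O=C/C=C(\C)CCCC(C)(C)/C=C/C=C(/C)O[Si](C)(C)C(C)(C)C | intermediate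
14 | (5S,8R,9R,10S)-8α-(tert-butyldimethylsilyloxy)drim-6-en-11-al | O=C[C@@H]1[C@@]2(C)CCCC(C)(C)[C@@H]2C=C[C@@]1(C)O[Si](C)(C)C(C)(C)C | intermediate
15 | 8α-(tert-butyldimethylsilyloxy)driman-11-al | O=C[C@@H]1[C@@]2(C)CCCC(C)(C)[C@@H]2CC[C@@]1(C)O[Si](C)(C)C(C)(C)C | intermediate
16 | 8α-(tert-butyldimethylsilyloxy)-13,14,15,16-tetranorlabd-11-ene | C=C[C@@H]1[C@@]2(C)CCCC(C)(C)[C@@H]2CC[C@@]1(C)O[Si](C)(C)C(C)(C)C | intermediate
17 | B-alkyl-9-BBN borane of 16 (boron on C12) | B1(CC[C@@H]3[C@@]4(C)CCCC(C)(C)[C@@H]4CC[C@@]3(C)O[Si](C)(C)C(C)(C)C)C2CCCC1CCC2 | intermediate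
18 | ethyl 8α-(tert-butyldimethylsilyloxy)labd-13E-en-15-oate | CCOC(=O)/C=C(\C)CC[C@@H]1[C@@]2(C)CCCC(C)(C)[C@@H]2CC[C@@]1(C)O[Si](C)(C)C(C)(C)C | intermediate
19 | 8α-(tert-butyldimethylsilyloxy)labd-13E-en-15-ol | OC/C=C(\C)CC[C@@H]1[C@@]2(C)CCCC(C)(C)[C@@H]2CC[C@@]1(C)O[Si](C)(C)C(C)(C)C | intermediate
20 | (5S,8R,9R,10S)-labd-13E-ene-8α,15-diol | OC/C=C(\C)CC[C@@H]1[C@@]2(C)CCCC(C)(C)[C@@H]2CC[C@@]1(C)O | intermediate
21 | malonic acid | OC(=O)CC(=O)O | starting material
22 | bis[(13E)-8α-hydroxylabd-13-en-15-yl] propanedioate (CNP0254645.1) | C/C(=C\COC(=O)CC(=O)OC/C=C(\C)CC[C@@H]1[C@@]2(C)CCCC(C)(C)[C@@H]2CC[C@@]1(C)O)CC[C@@H]1[C@@]2(C)CCCC(C)(C)[C@@H]2CC[C@@]1(C)O | target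

**Step count**

Total: 15 steps. Longest linear sequence: 14 steps (steps 2 to 15, from 2,2-dimethylpent-4-enal 3). Step 1 is a one-step side branch whose product 2 is used in steps 4 and 12.

**Steps most likely to fail**

Step 9. Facial control may be lost: silyl transfer from the dienol ether to the acidic catalyst could release an achiral silyl triflimide that takes over the catalysis, or the chiral cation may discriminate the faces of the hindered β,β-disubstituted enal poorly. The fallback gives up catalyst control and separates the enantiomers, using aluminium-promoted intramolecular Diels–Alder closure of a decatrienal and resolution through diastereomeric esters, both established operations. Setting out from 13, Me2AlCl (1.5 equiv, CH2Cl2, −78 → −20 °C) should give the racemic cycloadduct, that is 14 together with its mirror image ent-8α-(tert-butyldimethylsilyloxy)drim-6-en-11-al F1. NaBH4 in MeOH should reduce both to 8α-(tert-butyldimethylsilyloxy)drim-6-en-11-ol F2 and its enantiomer ent-8α-(tert-butyldimethylsilyloxy)drim-6-en-11-ol F3. Esterification with (S)-O-methylmandelic acid (DCC, DMAP) should give the diastereomeric esters 8α-(tert-butyldimethylsilyloxy)drim-6-en-11-yl (S)-O-methylmandelate F4 and its diastereomer from the mirror-image alcohol F5, to be separated by chromatography. iBu2AlH releases F2 from F4, and Dess–Martin oxidation brings the sequence back to the route at 14.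

Step 7. The dienol ether may be lost by protodesilylation or silyl migration during hydride reduction, aqueous work-up and the oxidation that follows, returning the β,γ-enone. The fallback reorders the sequence so that the silyl group is introduced last and never meets hydride or oxidant. Setting out from 9, iBu2AlH should give (2E,8E)-3,7,7-trimethyldodeca-2,8-diene-1,11-diol F6. MnO2, which oxidises only the allylic hydroxyl, should give (2E,8E)-11-hydroxy-3,7,7-trimethyldodeca-2,8-dienal F7. Dess–Martin periodinane with pyridine should then give (2E,8E)-3,7,7-trimethyl-11-oxododeca-2,8-dienal F8. TBSOTf (1.05 equiv) with Et3N at −78 °C should silylate the far more acidic ketone methylene, coming back to the route at 13.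

Step 12. Hydroboration at the congested vinyl group and transmetalation of the branched borane may be slow, so that triflate hydrolysis and protodeboronation outrun the coupling. The fallback builds the side chain by two carbonyl olefinations instead of a cross-coupling. Setting out from 15, Horner–Wadsworth–Emmons reaction with diethyl (2-oxopropyl)phosphonate (Ba(OH)2, wet THF) should give (11E)-8α-(tert-butyldimethylsilyloxy)-14,15-dinorlabd-11-en-13-one F9. Hydrogenation (H2, Pd/C, EtOAc) should give 8α-(tert-butyldimethylsilyloxy)-14,15-dinorlabdan-13-one F10. A second Horner–Wadsworth–Emmons reaction with triethyl phosphonoacetate (NaH, THF, reflux) should favour the 13E enoate, which after chromatographic removal of the geometric isomer rejoins the route at 18.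

**Further compounds**

F1 | step 9 | ent-8α-(tert-butyldimethylsilyloxy)drim-6-en-11-al (mirror image of 14) | O=C[C@H]1[C@]2(C)CCCC(C)(C)[C@H]2C=C[C@]1(C)O[Si](C)(C)C(C)(C)C
F2 | step 9 | 8α-(tert-butyldimethylsilyloxy)drim-6-en-11-ol | OC[C@@H]1[C@@]2(C)CCCC(C)(C)[C@@H]2C=C[C@@]1(C)O[Si](C)(C)C(C)(C)C
F3 | step 9 | ent-8α-(tert-butyldimethylsilyloxy)drim-6-en-11-ol (mirror image of F2) | OC[C@H]1[C@]2(C)CCCC(C)(C)[C@H]2C=C[C@]1(C)O[Si](C)(C)C(C)(C)C
F4 | step 9 | 8α-(tert-butyldimethylsilyloxy)drim-6-en-11-yl (S)-2-methoxy-2-phenylacetate | CO[C@H](C(=O)OC[C@@H]1[C@@]2(C)CCCC(C)(C)[C@@H]2C=C[C@@]1(C)O[Si](C)(C)C(C)(C)C)c1ccccc1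
F5 | step 9 | (S)-2-methoxy-2-phenylacetate of F3 | CO[C@H](C(=O)OC[C@H]1[C@]2(C)CCCC(C)(C)[C@H]2C=C[C@]1(C)O[Si](C)(C)C(C)(C)C)c1ccccc1
F6 | step 7 | (2E,8E)-3,7,7-trimethyldodeca-2,8-diene-1,11-diol | OC/C=C(\C)CCCC(C)(C)/C=C/CC(C)O
F7 | step 7 | (2E,8E)-11-hydroxy-3,7,7-trimethyldodeca-2,8-dienal | O=C/C=C(\C)CCCC(C)(C)/C=C/CC(C)O
F8 | step 7 | (2E,8E)-3,7,7-trimethyl-11-oxododeca-2,8-dienal | O=C/C=C(\C)CCCC(C)(C)/C=C/CC(C)=O
F9 | step 12 | (11E)-8α-(tert-butyldimethylsilyloxy)-14,15-dinorlabd-11-en-13-one | CC(=O)/C=C/[C@@H]1[C@@]2(C)CCCC(C)(C)[C@@H]2CC[C@@]1(C)O[Si](C)(C)C(C)(C)C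
F10 | step 12 | 8α-(tert-butyldimethylsilyloxy)-14,15-dinorlabdan-13-one | CC(=O)CC[C@@H]1[C@@]2(C)CCCC(C)(C)[C@@H]2CC[C@@]1(C)O[Si](C)(C)C(C)(C)C
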